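**Retrosynthetic overview**
1. Target ⇒ open the dihydrofuran C–O bond (5-exo opening of an (R)-prenyl epoxide by the phenol para to the ketone) and trace the carbinol C–O bond back to a C–B bond ⇒ an achiral (E)-5'-prenyl-2',4'-dihydroxychalcone that already carries the chroman.
2. Prenylchalcone ⇒ Claisen–Schmidt condensation of 5-prenyl-2,4-dihydroxyacetophenone with 2,2-dimethylchroman-6-carbaldehyde.
3. Chroman aldehyde ⇒ 4-hydroxybenzaldehyde + isoprene (C-prenylation, then proton-initiated cyclization of the ortho-prenylphenol).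
4. Prenyl ketone ⇒ 2,4-dihydroxyacetophenone + 2-methylbut-3-en-2-ol (electrophilic C-prenylation).
5. Ring order: the chroman ring is formed first (step 1); the dihydrofuran ring is formed last (step 4), in the same operation that sets both stereocenters.

Assumption: the (R,S) antipode of Josiphos is taken to give the (S)-benzylic boronate, and so the (S)-carbinol, from the (E)-chalcone, by analogy with simple aryl enones. If a pilot run shows the opposite sense, the (S,R) antipode is used with nothing else changed.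

**Step 1**
Reactants: 1 4-hydroxybenzaldehyde; 2 isoprene (2-methylbuta-1,3-diene)
Product: 4 2,2-dimethyl-3,4-dihydro-2H-chromene-6-carbaldehyde, via ortho-prenylphenol 3 (not isolated)
Conditions: 85% H3PO4, isoprene (2 equiv), xylene, 30–35 °C, 16 h
Reagents that add atoms: none
Why: Tandem Friedel–Crafts prenylation and Markovnikov phenol–alkene cycloetherification, in which the dimethylallyl cation from protonated isoprene attacks the only activated position (ortho to OH, meta to CHO) and the ortho-prenylphenol 3 is then protonated to a tertiary cation that the phenol oxygen traps to close the chroman, copying the prenylation/proton-initiated cyclization of chroman biosynthesis; no stereocenter is formed.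

**Step 2**
Reactants: 5 2,4-dihydroxyacetophenone; 6 2-methylbut-3-en-2-ol
Product: 7 1-[2,4-dihydroxy-5-(3-methylbut-2-en-1-yl)phenyl]ethan-1-one
Conditions: BF3·OEt2 (0.3 equiv), dioxane, rt, 6 h; chromatography
Reagents that add atoms: none
Why: Friedel–Crafts C-prenylation through the BF3-generated dimethylallyl cation, which substitutes the resorcinol ring mainly at C5 (ortho to the free 4-OH, para to the chelated 2-OH and less hindered than C3), the chemical counterpart of an aromatic prenyltransferase; 7 is separated from the minor 3-prenyl isomer and recovered 5, and no stereocenter is formed.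

**Step 3**
Reactants: 7 1-[2,4-dihydroxy-5-(3-methylbut-2-en-1-yl)phenyl]ethan-1-one; 4 2,2-dimethyl-3,4-dihydro-2H-chromene-6-carbaldehyde
Product: 8 (2E)-1-[2,4-dihydroxy-5-(3-methylbut-2-en-1-yl)phenyl]-3-(2,2-dimethyl-3,4-dihydro-2H-chromen-6-yl)prop-2-en-1-one
Conditions: KOH (6 equiv), EtOH/H2O, 0 °C to rt, 48 h; then cold aq. HCl to pH 5
Reagents that add atoms: none
Why: Claisen–Schmidt (crossed aldol) condensation in which the methyl ketone enolate adds to the non-enolizable aldehyde and E1cB dehydration gives the thermodynamically favored (E)-enone, the prenyl group and the chroman being inert to base; no stereocenter is formed.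

**Step 4**
Reactants: 8 (2E)-1-[2,4-dihydroxy-5-(3-methylbut-2-en-1-yl)phenyl]-3-(2,2-dimethyl-3,4-dihydro-2H-chromen-6-yl)prop-2-en-1-one
Product: 12 (3S)-3-(2,2-dimethyl-3,4-dihydro-2H-chromen-6-yl)-3-hydroxy-1-[(2S)-6-hydroxy-2-(2-hydroxypropan-2-yl)-2,3-dihydro-1-benzofuran-5-yl]propan-1-one (target CNP0419761.2), via β-boryl ketone 9 (not isolated), via prenyl hydroxy ketone 10 (not isolated), via epoxy alcohol 11 (not isolated)
Conditions: CuCl (5 mol %), NaOtBu (10 mol %), (R,S)-Josiphos C36H44FeP2 (6 mol %), B2pin2 (1.5 equiv), MeOH (3 equiv), THF, rt; then evaporate, D-fructose-derived Shi ketone (0.4 equiv), Oxone (2KHSO5·KHSO4·K2SO4; 4 equiv KHSO5), K2CO3, Na2H2EDTA (excess over Cu), Bu4NHSO4, MeCN/dimethoxymethane/aq. Na2B4O7 buffer (pH 10.5), 0 °C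
Reagents that add atoms: potassium peroxymonosulfate (active component of Oxone), [K+].[O-]S(=O)(=O)OO, supplies both new oxygen atoms of 12; bis(pinacolato)diboron, CC1(C)OB(OC1(C)C)B1OC(C)(C)C(C)(C)O1, supplies the boron of 9 only, which is replaced by OH
Why: Proposed new method: a copper-catalyzed asymmetric conjugate borylation of the (E)-chalcone (known reaction type; the Josiphos-bound boryl-copper adds to one enone face to give the (S)-benzylic boronate 9 and leaves the unactivated prenyl alkene alone) is telescoped with a Shi epoxidation in which the same Oxone charge first oxidizes the C–B bond to C–OH with retention (peroxide attack at boron, then 1,2-shift, giving 10) and then, through the chiral dioxirane of the fructose-derived ketone, epoxidizes the trisubstituted prenyl alkene on one face to the (R)-epoxide 11, which the neighboring phenoxide para to the ketone (ionized at pH 10.5) opens 5-exo-tet with inversion at the secondary carbon to give the (2S)-hydroxyisopropyl-dihydrofuran as in the presumed epoxide/phenol biosynthesis; the two stereocenters are remote and each is set by its own catalyst, and the closest known reactions are chalcone β-borylation/oxidation to β-hydroxy ketones and Shi epoxidation/cyclization of protected ortho-prenylphenols.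

**Compound list**
1 | 4-hydroxybenzaldehyde | O=Cc1ccc(O)cc1 | starting material
2 | isoprene (2-methylbuta-1,3-diene) | C=CC(C)=C | starting material
3 | 4-hydroxy-3-(3-methylbut-2-en-1-yl)benzaldehyde | CC(C)=CCc1cc(C=O)ccc1O | intermediate
4 | 2,2-dimethyl-3,4-dihydro-2H-chromene-6-carbaldehyde | CC1(C)CCc2cc(C=O)ccc2O1 | intermediate
5 | 2,4-dihydroxyacetophenone | CC(=O)c1ccc(O)cc1O | starting material
6 | 2-methylbut-3-en-2-ol | CC(C)(O)C=C | starting material
7 | 1-[2,4-dihydroxy-5-(3-methylbut-2-en-1-yl)phenyl]ethan-1-one | CC(=O)c1cc(CC=C(C)C)c(O)cc1O | intermediate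
8 | (2E)-1-[2,4-dihydroxy-5-(3-methylbut-2-en-1-yl)phenyl]-3-(2,2-dimethyl-3,4-dihydro-2H-chromen-6-yl)prop-2-en-1-one | CC1(C)CCc2cc(/C=C/C(=O)c3cc(CC=C(C)C)c(O)cc3O)ccc2O1 | intermediate
9 | (3S)-1-[2,4-dihydroxy-5-(3-methylbut-2-en-1-yl)phenyl]-3-(2,2-dimethyl-3,4-dihydro-2H-chromen-6-yl)-3-(4,4,5,5-tetramethyl-1,3,2-dioxaborolan-2-yl)propan-1-one | CC1(C)CCc2cc([C@@H](B3OC(C)(C)C(C)(C)O3)CC(=O)c4cc(CC=C(C)C)c(O)cc4O)ccc2O1 | intermediate
10 | (3S)-1-[2,4-dihydroxy-5-(3-methylbut-2-en-1-yl)phenyl]-3-(2,2-dimethyl-3,4-dihydro-2H-chromen-6-yl)-3-hydroxypropan-1-one | CC1(C)CCc2cc([C@@H](O)CC(=O)c3cc(CC=C(C)C)c(O)cc3O)ccc2O1 | intermediate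
11 | (3S)-1-[5-{[(2R)-3,3-dimethyloxiran-2-yl]methyl}-2,4-dihydroxyphenyl]-3-(2,2-dimethyl-3,4-dihydro-2H-chromen-6-yl)-3-hydroxypropan-1-one | CC1(C)CCc2cc([C@@H](O)CC(=O)c3cc(C[C@H]4OC4(C)C)c(O)cc3O)ccc2O1 | intermediate
12 | (3S)-3-(2,2-dimethyl-3,4-dihydro-2H-chromen-6-yl)-3-hydroxy-1-[(2S)-6-hydroxy-2-(2-hydroxypropan-2-yl)-2,3-dihydro-1-benzofuran-5-yl]propan-1-one | CC1(C)CCc2cc([C@@H](O)CC(=O)c3cc4c(cc3O)O[C@H](C(C)(C)O)C4)ccc2O1 | target

**Totals**
Total step count: 4. Longest linear sequence: 3 steps (5 → 7 → 8 → 12); step 1 supplies aldehyde 4 in a one-step side branch.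

**Steps most likely to fail, with fallbacks**

Step 4 is the highest risk. The two free phenols may slow copper turnover, copper residues may decompose Oxone, the free phenoxide may be over-oxidized, and the β-hydroxy ketone may suffer retro-aldol cleavage or elimination at pH 10.5. The fallback moves the ring closure to the acetophenone stage and separates the two oxidations. It sets out from 7: selective silylation of the non-chelated 4-OH (TBSCl, imidazole, DMF, 0 °C) gives 1-[4-(tert-butyldimethylsilyloxy)-2-hydroxy-5-(3-methylbut-2-en-1-yl)phenyl]ethan-1-one F1. Shi epoxidation with the same fructose-derived ketone gives 1-[4-(tert-butyldimethylsilyloxy)-5-{[(2R)-3,3-dimethyloxiran-2-yl]methyl}-2-hydroxyphenyl]ethan-1-one F2. Bu4NF in THF at 0 °C removes the silyl group, and the liberated phenoxide closes the ring with inversion to 1-[(2S)-6-hydroxy-2-(2-hydroxypropan-2-yl)-2,3-dihydro-1-benzofuran-5-yl]ethan-1-one F3. Claisen–Schmidt condensation of F3 with 4 (KOH, EtOH), now with only one chelated phenol, gives (2E)-3-(2,2-dimethyl-3,4-dihydro-2H-chromen-6-yl)-1-[(2S)-6-hydroxy-2-(2-hydroxypropan-2-yl)-2,3-dihydro-1-benzofuran-5-yl]prop-2-en-1-one F4. CuCl/Josiphos/B2pin2 borylation gives (3S)-3-(2,2-dimethyl-3,4-dihydro-2H-chromen-6-yl)-1-[(2S)-6-hydroxy-2-(2-hydroxypropan-2-yl)-2,3-dihydro-1-benzofuran-5-yl]-3-(4,4,5,5-tetramethyl-1,3,2-dioxaborolan-2-yl)propan-1-one F5, which NaBO3·4H2O in THF/H2O oxidizes with retention, and the fallback comes back to the route at 12.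

Step 2 is the next risk: the yield is low, and the 3-prenyl isomer, bis-prenylation and acid-induced chroman formation compete. The fallback delivers the prenyl group through oxygen. It sets out from 5: O-alkylation of the non-chelated 4-OH (prenyl bromide, K2CO3, acetone, reflux) gives 1-[2-hydroxy-4-(3-methylbut-2-en-1-yloxy)phenyl]ethan-1-one F6. A 1,3-shift of the prenyl group from oxygen to the adjacent, less hindered C5, promoted by montmorillonite K10 (acidic aluminosilicate clay, idealised Al2Si4O10(OH)2·nH2O) in CH2Cl2 at 0 °C, comes back to the route at 7.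

Step 1 is the third risk: the formyl group deactivates the ring toward Friedel–Crafts attack, and isoprene oligomerizes in acid. The fallback separates C–C from C–O bond formation and uses the phenoxide as the nucleophile. It sets out from 1: ortho-C-prenylation with prenyl bromide in aqueous KOH gives 3, now isolated, and Amberlyst 15 (sulfonic acid resin) in toluene at 60 °C cyclizes it, coming back to the route at 4. This fallback makes no compound outside the list: none F0.

**Further compounds**
F1 | step 4 | 1-[4-(tert-butyldimethylsilyloxy)-2-hydroxy-5-(3-methylbut-2-en-1-yl)phenyl]ethan-1-one | CC(=O)c1cc(CC=C(C)C)c(O[Si](C)(C)C(C)(C)C)cc1O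
F2 | step 4 | 1-[4-(tert-butyldimethylsilyloxy)-5-{[(2R)-3,3-dimethyloxiran-2-yl]methyl}-2-hydroxyphenyl]ethan-1-one | CC(=O)c1cc(C[C@H]2OC2(C)C)c(O[Si](C)(C)C(C)(C)C)cc1O
F3 | step 4 | 1-[(2S)-6-hydroxy-2-(2-hydroxypropan-2-yl)-2,3-dihydro-1-benzofuran-5-yl]ethan-1-one | CC(=O)c1cc2c(cc1O)O[C@H](C(C)(C)O)C2
F4 | step 4 | (2E)-3-(2,2-dimethyl-3,4-dihydro-2H-chromen-6-yl)-1-[(2S)-6-hydroxy-2-(2-hydroxypropan-2-yl)-2,3-dihydro-1-benzofuran-5-yl]prop-2-en-1-one | CC1(C)CCc2cc(/C=C/C(=O)c3cc4c(cc3O)O[C@H](C(C)(C)O)C4)ccc2O1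
F5 | step 4 | (3S)-3-(2,2-dimethyl-3,4-dihydro-2H-chromen-6-yl)-1-[(2S)-6-hydroxy-2-(2-hydroxypropan-2-yl)-2,3-dihydro-1-benzofuran-5-yl]-3-(4,4,5,5-tetramethyl-1,3,2-dioxaborolan-2-yl)propan-1-one | CC1(C)CCc2cc([C@@H](B3OC(C)(C)C(C)(C)O3)CC(=O)c4cc5c(cc4O)O[C@H](C(C)(C)O)C5)ccc2O1
F6 | step 2 | 1-[2-hydroxy-4-(3-methylbut-2-en-1-yloxy)phenyl]ethan-1-one | CC(=O)c1ccc(OCC=C(C)C)cc1O
F0 | step 1 | none | none
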